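**Plan** (flavanone numbering: O1, C2, C3, C4, C4a, C5–C8, C8a)
- Cuts: the aryl ether bond O1–C8a of ring C; the C2–O1 bond (made as C–B on the β-carbon of a chalcone, then C–O); the C2–C3 bond (the chalcone C=C, by Claisen–Schmidt condensation); in the benzofuran part, the furan ring (alkyne annulation on a phenol) and the prenyl C=C (metathesis of an allyl group placed by Claisen rearrangement).
- Forward order: ring A ketone 4 and benzofuran aldehyde 10 (furan ring closed first) are joined to chalcone 11; C2 is oxygenated; C4 is reduced; ring C is closed last; C4 is re-oxidised and the MOM groups are removed.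
- Enabling feature: C8a is the one ring-A carbon meta to both oxygenated carbons C5 and C7. With fluorine on C8a and O1 tied to it through C2–C3–C4–C4a, a C2 alkoxide displaces fluoride and closes six-membered ring C. C4 is held as an alcohol for this event, so no β-alkoxy ketone is present (no retro-aldol, no β-elimination); the ketone is restored afterwards under neutral conditions.
- Stereochemistry: C2 (S) comes from a copper-catalysed enantioselective conjugate borylation of 11, oxidised with retention; no later step breaks a bond at C2.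

Key step: step 10

Assumption: (R,S)-Josiphos is taken, by analogy with β-aryl enoates, to give the (S)-boronate 12; the sense is to be confirmed on 13 (MTPA esters), and the antipodal ligand is used if it proves opposite.

Step 1
Reactants: 1 5-fluorobenzene-1,3-diol
Product: 3 1-(2-fluoro-4,6-dihydroxyphenyl)ethan-1-one, via ketiminium chloride 2 (not isolated)
Conditions: MeCN, HCl (gas), ZnCl2 (0.3 equiv), Et2O, 0 °C; then H2O, 100 °C
Reagents that add atoms: acetonitrile, CC#N; water, O (the carbonyl oxygen); hydrogen chloride, Cl (chloride held in 2 only)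
Why: Houben–Hoesch acylation, in which the nitrilium electrophile should attack C4 of the resorcinol (para to one hydroxyl, ortho to the other, as with other 5-substituted resorcinols) rather than the doubly flanked C2, and the ketiminium salt is hydrolysed to the ketone.

Step 2
Reactants: 3 1-(2-fluoro-4,6-dihydroxyphenyl)ethan-1-one
Product: 4 1-[2-fluoro-4,6-bis(methoxymethoxy)phenyl]ethan-1-one
Conditions: NaH (2.2 equiv), MOMCl (2.4 equiv), DMF, 0 °C → rt
Reagents that add atoms: chloromethyl methyl ether, COCCl
Why: Williamson-type O-alkylation of both sodium phenoxides, the hydrogen-bonded ortho hydroxyl included, gives the base-stable bis-MOM ether.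

Step 3
Reactants: 5 4-hydroxy-3-iodobenzaldehyde
Product: 6 3-iodo-4-(prop-2-en-1-yloxy)benzaldehyde
Conditions: allyl bromide, K2CO3, DMF, rt
Reagents that add atoms: allyl bromide, C=CCBr
Why: Williamson ether synthesis, the phenoxide displacing bromide from the allylic halide (SN2).

Step 4
Reactants: 6 3-iodo-4-(prop-2-en-1-yloxy)benzaldehyde
Product: 7 4-hydroxy-3-iodo-5-(prop-2-en-1-yl)benzaldehyde
Conditions: N,N-diethylaniline, 190 °C
Reagents that add atoms: none
Why: Aromatic Claisen rearrangement, the [3,3]-sigmatropic shift delivering the allyl group to the free ortho carbon, where tautomerisation restores the phenol (the iodinated ortho carbon offers no such exit).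

Step 5
Reactants: 7 4-hydroxy-3-iodo-5-(prop-2-en-1-yl)benzaldehyde
Product: 9 7-(prop-2-en-1-yl)-1-benzofuran-5-carbaldehyde, via silylalkynylphenol 8 (not isolated)
Conditions: ethynyltrimethylsilane, Pd(PPh3)2Cl2 (3 mol %), CuI (copper iodide, 6 mol %), Et3N, THF, rt; then Bu4NF (1.5 equiv), 60 °C
Reagents that add atoms: ethynyltrimethylsilane, C#C[Si](C)(C)C (the two alkyne carbons stay)
Why: Sonogashira coupling at the C–I bond gives 8, after which fluoride removes the silyl group and the ortho-alkynyl phenoxide closes the furan ring by copper-assisted 5-endo-dig hydroalkoxylation (any 2-silylbenzofuran formed early is desilylated by the same fluoride).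

Step 6
Reactants: 9 7-(prop-2-en-1-yl)-1-benzofuran-5-carbaldehyde
Product: 10 7-(3-methylbut-2-en-1-yl)-1-benzofuran-5-carbaldehyde
Conditions: 2-methylbut-2-ene (large excess), second-generation Grubbs catalyst RuCl2(=CHPh)(PCy3)(H2IMes) (3 mol %), CH2Cl2, 40 °C
Reagents that add atoms: 2-methylbut-2-ene, CC=C(C)C
Why: Olefin cross-metathesis of the terminal allyl group with excess 2-methylbut-2-ene should turn allyl into prenyl, the trisubstituted product and the furan C2=C3 bond being poor metathesis partners.

Step 7
Reactants: 4 1-[2-fluoro-4,6-bis(methoxymethoxy)phenyl]ethan-1-one; 10 7-(3-methylbut-2-en-1-yl)-1-benzofuran-5-carbaldehyde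
Product: 11 (2E)-1-[2-fluoro-4,6-bis(methoxymethoxy)phenyl]-3-[7-(3-methylbut-2-en-1-yl)-1-benzofuran-5-yl]prop-2-en-1-one
Conditions: KOH, EtOH–THF, 0 °C → rt
Reagents that add atoms: none
Why: Claisen–Schmidt condensation (crossed aldol addition of the methyl ketone to the non-enolisable aldehyde, then E1cB loss of water) should give the E-enone.

Step 8
Reactants: 11 the chalcone
Product: 13 (3S)-1-[2-fluoro-4,6-bis(methoxymethoxy)phenyl]-3-hydroxy-3-[7-(3-methylbut-2-en-1-yl)-1-benzofuran-5-yl]propan-1-one, via boryl ketone 12 (not isolated)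
Conditions: B2pin2 (1.1 equiv), CuCl (3 mol %), NaOtBu (6 mol %), (R,S)-Josiphos [(R)-1-{(S)-2-(diphenylphosphino)ferrocenyl}ethyldicyclohexylphosphine] (3 mol %), MeOH (2 equiv), THF, rt; then NaBO3·4H2O, THF–H2O, rt
Reagents that add atoms: bis(pinacolato)diboron, CC1(C)OB(OC1(C)C)B1OC(C)(C)C(C)(C)O1 (boron held in 12 only); sodium perborate, [Na+].[Na+].O[B-]1(O)OO[B-](O)(O)OO1 (the hydroxyl oxygen of 13)
Why: Copper-catalysed enantioselective conjugate borylation (the ligand-bound copper boryl adds to one face of the enone, methanol turning over the copper enolate) sets C3, and perborate oxidation replaces boron by oxygen with retention through 1,2-migration of carbon from boron to oxygen.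

Step 9
Reactants: 13 the (3S)-β-hydroxy ketone
Product: 14 (3S)-1-[2-fluoro-4,6-bis(methoxymethoxy)phenyl]-3-[7-(3-methylbut-2-en-1-yl)-1-benzofuran-5-yl]propane-1,3-diol (both C1 epimers)
Conditions: NaBH4, MeOH–THF, 0 °C
Reagents that add atoms: none
Why: Borohydride 1,2-reduction of the aryl ketone; the new carbinol centre is left as a mixture because it is oxidised again in step 11, and C3 is not touched.

Step 10
Reactants: 14 the (3S)-1,3-diol
Product: 15 (2S)-5,7-bis(methoxymethoxy)-2-[7-(3-methylbut-2-en-1-yl)-1-benzofuran-5-yl]-3,4-dihydro-2H-1-benzopyran-4-ol (both C4 epimers)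
Conditions: KOtBu (2.5 equiv), THF, 65 °C
Reagents that add atoms: none
Why: KOtBu converts both hydroxyls into alkoxides, and the C3 alkoxide (O1 of the target) adds to the fluorine-bearing ring-A carbon (C8a of the product) with loss of fluoride, through a Meisenheimer-type or concerted transition state whose charge on C8, C6 and C4a is tolerated because both MOM-oxygens are meta to the carbon attacked. The closest known reaction type is the intramolecular nucleophilic aromatic substitution of alkoxides on non-activated aryl fluorides that gives chromans and dihydrobenzofurans. Ring C closes in the 6-exo-trig mode, and the C1 alkoxide stays a spectator because it could reach the same carbon only through a four-membered ring. No new stereocentre is formed: the C–O bond at the carbinol carbon is not broken, so the (S) configuration passes unchanged into C2 of 15, and the C4 epimers are carried on together. The selectivity needed is that closure occurs without any process that scrambles C2; holding C4 as an alcohol secures this, since no β-alkoxy ketone is present that could undergo retro-aldol cleavage or β-elimination in base, and the fluorine marks the single carbon to be attacked.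

Step 11
Reactants: 15 the (2S)-flavan-4-ol
Product: 16 (2S)-5,7-bis(methoxymethoxy)-2-[7-(3-methylbut-2-en-1-yl)-1-benzofuran-5-yl]-2,3-dihydro-4H-1-benzopyran-4-one
Conditions: (n-Pr)4N[RuO4] (5 mol %), N-methylmorpholine N-oxide (1.5 equiv), 4 Å molecular sieves, CH2Cl2, rt
Reagents that add atoms: none
Why: Ley–Griffith oxidation of the benzylic secondary alcohol under neutral conditions should converge both C4 epimers to the ketone without touching C2, the alkene, the furan or the acetals.

Step 12
Reactants: 16 the bis-MOM flavanone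
Product: 17 abyssinoflavanone VI, (2S)-5,7-dihydroxy-2-[7-(3-methylbut-2-en-1-yl)-1-benzofuran-5-yl]-2,3-dihydro-4H-1-benzopyran-4-one
Conditions: HCl (1.25 M in MeOH), 40 °C
Reagents that add atoms: none
Why: Acid-catalysed transacetalisation of both MOM ethers to dimethoxymethane; the flavanone stereocentre is not labile in acid, and the prenyl group has no neighbouring hydroxyl with which to cyclise.

**Compound list**
1 | 5-fluorobenzene-1,3-diol | Oc1cc(O)cc(F)c1 | starting material
2 | 1-(2-fluoro-4,6-dihydroxyphenyl)ethan-1-iminium chloride (not isolated) | CC(=[NH2+])c1c(O)cc(O)cc1F.[Cl-] | intermediate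
3 | 1-(2-fluoro-4,6-dihydroxyphenyl)ethan-1-one | CC(=O)c1c(O)cc(O)cc1F | intermediate
4 | 1-[2-fluoro-4,6-bis(methoxymethoxy)phenyl]ethan-1-one | CC(=O)c1c(OCOC)cc(OCOC)cc1F | intermediate
5 | 4-hydroxy-3-iodobenzaldehyde | O=Cc1ccc(O)c(I)c1 | starting material
6 | 3-iodo-4-(prop-2-en-1-yloxy)benzaldehyde | O=Cc1ccc(OCC=C)c(I)c1 | intermediate
7 | 4-hydroxy-3-iodo-5-(prop-2-en-1-yl)benzaldehyde | O=Cc1cc(I)c(O)c(CC=C)c1 | intermediate
8 | 4-hydroxy-3-(prop-2-en-1-yl)-5-[(trimethylsilyl)ethynyl]benzaldehyde (not isolated) | O=Cc1cc(CC=C)c(O)c(C#C[Si](C)(C)C)c1 | intermediate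
9 | 7-(prop-2-en-1-yl)-1-benzofuran-5-carbaldehyde | C=CCc1cc(C=O)cc2ccoc12 | intermediate
10 | 7-(3-methylbut-2-en-1-yl)-1-benzofuran-5-carbaldehyde | CC(C)=CCc1cc(C=O)cc2ccoc12 | intermediate
11 | (2E)-1-[2-fluoro-4,6-bis(methoxymethoxy)phenyl]-3-[7-(3-methylbut-2-en-1-yl)-1-benzofuran-5-yl]prop-2-en-1-one | CC(C)=CCc1cc(/C=C/C(=O)c3c(F)cc(OCOC)cc3OCOC)cc2ccoc12 | intermediate
12 | (3S)-1-[2-fluoro-4,6-bis(methoxymethoxy)phenyl]-3-[7-(3-methylbut-2-en-1-yl)-1-benzofuran-5-yl]-3-(4,4,5,5-tetramethyl-1,3,2-dioxaborolan-2-yl)propan-1-one (not isolated) | CC(C)=CCc1cc([C@@H](B3OC(C)(C)C(C)(C)O3)CC(=O)c4c(F)cc(OCOC)cc4OCOC)cc2ccoc12 | intermediate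
13 | (3S)-1-[2-fluoro-4,6-bis(methoxymethoxy)phenyl]-3-hydroxy-3-[7-(3-methylbut-2-en-1-yl)-1-benzofuran-5-yl]propan-1-one | CC(C)=CCc1cc([C@@H](O)CC(=O)c3c(F)cc(OCOC)cc3OCOC)cc2ccoc12 | intermediate
14 | (3S)-1-[2-fluoro-4,6-bis(methoxymethoxy)phenyl]-3-[7-(3-methylbut-2-en-1-yl)-1-benzofuran-5-yl]propane-1,3-diol (both C1 epimers) | CC(C)=CCc1cc([C@@H](O)CC(O)c3c(F)cc(OCOC)cc3OCOC)cc2ccoc12 | intermediate
15 | (2S)-5,7-bis(methoxymethoxy)-2-[7-(3-methylbut-2-en-1-yl)-1-benzofuran-5-yl]-3,4-dihydro-2H-1-benzopyran-4-ol (both C4 epimers) | CC(C)=CCc1cc([C@@H]2CC(O)c3c(OCOC)cc(OCOC)cc3O2)cc2ccoc12 | intermediate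
16 | (2S)-5,7-bis(methoxymethoxy)-2-[7-(3-methylbut-2-en-1-yl)-1-benzofuran-5-yl]-2,3-dihydro-4H-1-benzopyran-4-one | CC(C)=CCc1cc([C@@H]2CC(=O)c3c(OCOC)cc(OCOC)cc3O2)cc2ccoc12 | intermediate
17 | abyssinoflavanone VI, (2S)-5,7-dihydroxy-2-[7-(3-methylbut-2-en-1-yl)-1-benzofuran-5-yl]-2,3-dihydro-4H-1-benzopyran-4-one | CC(C)=CCc1cc([C@@H]2CC(=O)c3c(O)cc(O)cc3O2)cc2ccoc12 | target

**Step count and sequence**
Total: 12 steps. Longest linear sequence: 10 steps (steps 3–12, from 5); the ring A branch (steps 1–2) joins at step 7.

**Steps most likely to fail**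

1. Step 10 (key step). The non-activated C–F bond may be displaced too slowly by the hindered secondary alkoxide, and more forcing base or a dipolar solvent could move the prenyl double bond into conjugation with the benzofuran. The fallback sets out from 13 and comes back at 16, so steps 9 and 11 drop out. Ring C is closed on the ketone itself, where the carbonyl ortho to the C–F carbon stabilises the Meisenheimer intermediate and allows low temperature: KN(SiMe3)2 (1.0 equiv), THF, −78 → −20 °C, quench with AcOH. This is the known intramolecular substitution of β-hydroxy 2-fluoroaryl ketones to chroman-4-ones. It is not the first choice because the alkoxide of 13 can undergo reversible retro-aldol cleavage, so the enantiomeric purity of 16 would have to be checked. No compound outside the list is made (F0).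

2. Step 8. Facial selectivity of the copper boryl addition may be poor with this di-ortho-substituted aryl enone, or the addition may stall. The fallback sets out from 11 and comes back at 13. Juliá–Colonna epoxidation (poly-D-leucine, urea–H2O2, DBU, THF; poly-L-leucine is known to give the 2R,3S series with chalcones) should give [(2S,3R)-3-[7-(3-methylbut-2-en-1-yl)-1-benzofuran-5-yl]oxiran-2-yl][2-fluoro-4,6-bis(methoxymethoxy)phenyl]methanone F1. Reductive opening of the Cα–O bond with Na[PhSeB(OEt)3] (from (PhSe)2 and NaBH4, EtOH, AcOH, rt) then leaves the benzylic C–O bond untouched and gives 13.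

3. Step 7. Enolisation of the hindered, donor-substituted ketone may be slow, and during long exposure ethoxide or hydroxide may displace the fluorine ortho to the carbonyl. The fallback sets out from 4 and 10 and comes back at 11. A kinetic lithium enolate aldol addition (LiN(i-Pr)2, THF, −78 °C, then 10) gives rac-1-[2-fluoro-4,6-bis(methoxymethoxy)phenyl]-3-hydroxy-3-[7-(3-methylbut-2-en-1-yl)-1-benzofuran-5-yl]propan-1-one F2. Mesylation (MsCl, Et3N, CH2Cl2, 0 °C) to the corresponding methanesulfonate F3 and elimination with DBU in the same flask then give the E-enone 11 without any nucleophilic alkoxide present.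

**Further compounds**
F0 | step 10 | none | none
F1 | step 8 | [(2S,3R)-3-[7-(3-methylbut-2-en-1-yl)-1-benzofuran-5-yl]oxiran-2-yl][2-fluoro-4,6-bis(methoxymethoxy)phenyl]methanone | O=C(c1c(F)cc(OCOC)cc1OCOC)[C@H]1O[C@@H]1c1cc(CC=C(C)C)c2occc2c1
F2 | step 7 | rac-1-[2-fluoro-4,6-bis(methoxymethoxy)phenyl]-3-hydroxy-3-[7-(3-methylbut-2-en-1-yl)-1-benzofuran-5-yl]propan-1-one | CC(C)=CCc1cc(C(O)CC(=O)c3c(F)cc(OCOC)cc3OCOC)cc2ccoc12
F3 | step 7 | rac-3-[2-fluoro-4,6-bis(methoxymethoxy)phenyl]-1-[7-(3-methylbut-2-en-1-yl)-1-benzofuran-5-yl]-3-oxopropyl methanesulfonate | CC(C)=CCc1cc(C(OS(C)(=O)=O)CC(=O)c3c(F)cc(OCOC)cc3OCOC)cc2ccoc12
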